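**Remarks on the chemistry (assumptions)**
- The target has no stereogenic centre and is achiral. "Single enantiomer" is therefore read as "the single geometric isomer drawn", i.e. the Z exocyclic C5=CH double bond.
- Compounds 1, 5 and 9 are taken as catalogue chemicals.
- Metal or boron derivatives that are only the conjugate base of a numbered compound (the bromomagnesium acetylide of 2, the alkoxide of 3, the aryl borates of 12) are treated as forms of that compound and carry no number of their own.

Numbering used throughout: 1 aldehyde building block; 2 aryl alkyne; 3 propargylic alcohol; 4 ynone; 5 oxazole; 6 bicyclic cycloadduct; 7 2-ethoxyfuran; 8 butenolide; 9 4-methoxybenzaldehyde; 10 aldol adduct; 11 tri-O-methyl cadiolide A; 12 cadiolide A.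

## Analysis of the target

Cadiolide A is a fully substituted 2(5H)-furanone (ring atoms O1, C2(=O), C3, C4, C5). C3 carries a 3,5-dibromo-4-hydroxybenzoyl group, C4 a 3,5-dibromo-4-hydroxyphenyl ring and C5 an exocyclic 4-hydroxybenzylidene group. The only stereochemical element is the C5=CH double bond, which is Z (aryl on the side of O1). It is the thermodynamic isomer, because the E isomer would press the benzylidene ring against the C4 aryl ring.

The feature the route is built on: the aroyl carbon, C3 and C4 form an Ar–C(=O)–C3=C4–Ar unit whose two aryl rings are identical. C3 and C4 are thus the α- and β-carbons of a hidden symmetric 1,3-diarylpropynone, and what remains of the ring is only the three-atom C2(=O)–O1–C5 edge.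

Sensitive points are the four aryl C–Br bonds (no Pd(0) and no alkyllithium late in the route), the cross-conjugated dienyl lactone (Michael acceptor, base-labile, photo-isomerisable) and three acidic phenols. The bromine atoms must come in with the building blocks: the unbrominated 4-hydroxyphenyl ring is the most electron-rich of the three, so a late electrophilic bromination could not spare it.

The real difficulty is regiochemical. Four different substituents sit on four contiguous atoms of a five-membered lactone, with the aroyl group next to the lactone carbonyl and the aryl group next to the ylidene carbon.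

## Retrosynthetic reasoning

**12 ⇒ 11.** The three O–H bonds are traced back to three O–CH3 bonds. Methyl ethers survive an organomagnesium reagent, an oxidation, heating to 130 °C, aqueous acid and an amine base, and one Lewis-acid step removes all three. The forward reaction must cleave two hindered 2,6-dibromoanisoles and one anisole without touching the lactone, the ketone, the C–Br bonds or the Z alkene.

**11 ⇒ 8 + 9.** The exocyclic C5=CH bond is cut next. This brings in the only unbrominated ring as commercial aldehyde 9, so the bromination pattern is decided by the building blocks. The C5–H2 group of 8 is the γ-position of a vinylogous β-keto ester and is acidic enough for an amine-catalysed condensation. The forward reaction must give the Z isomer, which it does under thermodynamic control.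

**8 ⇒ 7 ⇒ 6 ⇒ 4 + 5 (key disconnection).** The C2–C3 and C4–C5 bonds of the lactone ring are cut at the same time.
- The C2(=O)–O1–C5 edge of 8 is recognised as the C5(OEt)–O1–C2(H) edge of oxazole 5; the N3=C4(Me) part of 5 is a leaving fragment.
- What is left of 8 is ynone 4, the hidden symmetric 1,3-diarylpropynone with both brominated rings in place.
- The cut is made here because it runs along the symmetry of the Ar–C(=O)–C3=C4–Ar unit. A cut through C3=C4, through the C4–aryl bond or through O1–C5 either needs two differently functionalised brominated building blocks or needs palladium next to four C–Br bonds.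
- The gain is a fully substituted furanone ring from an acyclic alkyne and a commercial heteroarene, in one metal-free operation.
- The forward reaction must join the ethoxy-bearing carbon of 5 to the aroyl-bearing alkyne carbon of 4 (and not the reverse), expel the nitrile fragment from 6 instead of reverting, and hydrolyse 7 to the conjugated lactone.

**4 ⇒ 3 ⇒ 2 + 1, and 2 ⇒ 1.** The ynone is cut between the carbonyl carbon and the alkyne: acetylide addition to aldehyde 1, then oxidation of 3. Alkyne 2 comes from the same aldehyde 1 by one-carbon homologation. Both brominated rings of the target therefore come from the single building block 1, and every step before the key step is routine.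

## Alternatives that were turned down

**Alternative 1:** the textbook disconnection of the C3=C4 bond. The forward key step is an intramolecular Knoevenagel condensation of the phenacyl β-keto ester A1, which gives 8; the route then continues as here.
- It separates the two identical aryl-bearing carbons. It therefore needs two different building blocks from the same bromoanisole, an α-hydroxy ketone and a β-keto acid equivalent, each two to three steps away, before they are joined through a base-labile phenacyl ester.
- The ring is made one bond at a time (ester C–O, then C3=C4).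
- The count to 8 is about two steps longer than in the chosen route.
- It is the route most chemists would draw first, so it fails the test of boldness. It is kept as a fallback.

**Alternative 2:** disconnection of the O1–C5 bond. The triketo ester A2 would be converted into its enol triflate A3, coupled under Sonogashira conditions with the commercial terminal alkyne that carries the third ring, and unmasked to the enynoic acid A4. A π-acid-catalysed 5-exo-dig lactonisation of A4 would give 11 directly.
- Geometry: only the Z isomer of A3 and A4 (carboxyl cis to the alkyne) can lactonise. In the tetrasubstituted, doubly acceptor-substituted alkene the ester and the aroyl group compete for that position with no element of control, and the E isomer puts the ketone oxygen next to the alkyne.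
- Ring size: the 4-methoxyphenyl group polarises the alkyne so that attack at the aryl-bearing carbon (6-endo) competes and would give the isomeric 2-pyranone A5.
- Chemoselectivity: Pd(0) must work in the presence of four aryl C–Br bonds.

**Alternative 3:** disconnection of the C4–aryl bond. The 3-aroyl tetronic acid A6 would be converted into the enol triflate A7 and coupled under Suzuki conditions with the boronic acid A8 to give 8.
- A8 carries two C–Br bonds and the product four, so oxidative addition into C–Br and oligomerisation compete with the desired coupling.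
- Triflation of the tricarbonyl system of A6 is ambident (ring enol or exocyclic enol).
- A6 itself needs an acylation/Dieckmann sequence of three to four steps.
- Again one bond is made per step, and the symmetry of the two brominated rings is not used.

Key step: step 4

## Route

Step 1
Reactants: 1 3,5-dibromo-4-methoxybenzaldehyde
Product: 2 1,3-dibromo-5-ethynyl-2-methoxybenzene
Conditions: dimethyl (1-diazo-2-oxopropyl)phosphonate (1.2 equiv), K2CO3 (2 equiv), MeOH/THF, 0 °C → rt
Reagents that add atoms: dimethyl (1-diazo-2-oxopropyl)phosphonate (Ohira–Bestmann reagent), CC(=O)C(=[N+]=[N-])P(=O)(OC)OC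
Why: Seyferth–Gilbert homologation in the Ohira–Bestmann variant: methanolysis of the acetyl group releases the diazomethylphosphonate anion, which olefinates the non-enolisable aldehyde and, after loss of N2 and a 1,2-hydrogen shift, gives the terminal alkyne; carbonate in methanol leaves the aryl C–Br bonds untouched, which an alkyllithium-based Corey–Fuchs sequence would not.

Step 2
Reactants: 2 1,3-dibromo-5-ethynyl-2-methoxybenzene; 1 3,5-dibromo-4-methoxybenzaldehyde
Product: 3 rac-1,3-bis(3,5-dibromo-4-methoxyphenyl)prop-2-yn-1-ol
Conditions: EtMgBr (1.0 equiv), THF, 0 °C → rt; then 1, 0 °C → rt; aq NH4Cl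
Reagents that add atoms: none
Why: Addition of an alkynyl Grignard reagent to a non-enolisable aryl aldehyde; EtMgBr deprotonates the C(sp)–H of 2 but should not undergo Br/Mg exchange with the aryl bromides at these temperatures; the carbinol centre forms as a racemate and is removed in step 3.

Step 3
Reactants: 3 rac-1,3-bis(3,5-dibromo-4-methoxyphenyl)prop-2-yn-1-ol
Product: 4 1,3-bis(3,5-dibromo-4-methoxyphenyl)prop-2-yn-1-one
Conditions: activated MnO2 (10 equiv), CH2Cl2, rt
Reagents that add atoms: none
Why: Heterogeneous MnO2 oxidation of a doubly activated (benzylic and propargylic) secondary alcohol to the conjugated ynone; over-oxidation is not possible and the aryl bromides and methyl ethers are inert.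

Step 4
Reactants: 4 1,3-bis(3,5-dibromo-4-methoxyphenyl)prop-2-yn-1-one; 5 5-ethoxy-4-methyl-1,3-oxazole
Product: 8 3-(3,5-dibromo-4-methoxybenzoyl)-4-(3,5-dibromo-4-methoxyphenyl)furan-2(5H)-one, via 7-oxa-2-azabicyclo[2.2.1]heptadiene adduct 6 (not isolated), via 2-ethoxyfuran 7 (not isolated)
Conditions: 5 (3 equiv), PhMe, 130 °C, sealed tube; then 2 M aq HCl, THF, rt
Reagents that add atoms: water, O
Why: Oxazole 5 reacts as a 2-azadiene through C2 and C5 with the triple bond of 4 in a thermal [4+2] cycloaddition to give bicycle 6, which undergoes [4+2] cycloreversion along the other pair of bonds and expels the N3=C4(Me) bridge as a nitrile, so that O1 and both former diene termini stay behind as the aromatic 2-ethoxyfuran 7; aqueous acid then protonates C5 of this push–pull furan and water hydrolyses the resulting O-ethyl lactonium ion to lactone 8. The closest known reaction type is the Diels–Alder/retro-Diels–Alder furan synthesis from 5-alkoxyoxazoles and acetylenic ketones or esters (the alkyne counterpart of the Kondrat'eva pyridine synthesis), followed by the usual acid hydrolysis of a 2-alkoxyfuran to a butenolide. The furanone ring is not closed by a cyclisation: its C2–C3 and C4–C5 bonds are both made in the intermolecular cycloaddition and the ring is set free by the extrusion, its C–O–C edge being taken over intact from the oxazole. No lasting stereocentre is created, since the two bridgehead centres of 6 form as a racemate and vanish on aromatisation. The selectivity needed is regiochemical: the ethoxy-bearing C5 of 5 must bond to the aroyl-bearing α-carbon of 4 and C2–H to the aryl-bearing β-carbon; the 5-alkoxy group makes C2 the nucleophilic diene terminus and the ketone makes the β-carbon the electrophilic alkyne terminus, so the polarised transition state places positive charge on the dialkoxy carbon and negative charge on the enolate α-carbon, which is the pairing that leads to 7. The direction of the cycloreversion is secured by the irreversible, aromatising loss of the nitrile, and protonation at C5 rather than C3 is secured by the acyl group on C3, which makes the α,β-unsaturated lactone the conjugated and stable tautomer. The step is metal-free and non-basic, so the four C–Br bonds and the methyl ethers are not at risk, and the meta-bromine atoms lower the LUMO of 4 and should help the cycloaddition.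

Step 5
Reactants: 8 3-(3,5-dibromo-4-methoxybenzoyl)-4-(3,5-dibromo-4-methoxyphenyl)furan-2(5H)-one; 9 4-methoxybenzaldehyde
Product: 11 (5Z)-3-(3,5-dibromo-4-methoxybenzoyl)-4-(3,5-dibromo-4-methoxyphenyl)-5-[(4-methoxyphenyl)methylidene]furan-2(5H)-one, via aldol adduct 10 (not isolated)
Conditions: piperidine (0.2 equiv), MeOH/CH2Cl2, rt, dark
Reagents that add atoms: none
Why: Vinylogous Knoevenagel (aldol) condensation: the C5–H2 group of 8 is the γ-position of a vinylogous β-keto ester, piperidine generates the 2-oxidofuran, which adds through C5 to 9, and E1cB loss of water from 10 gives the cross-conjugated dienyl lactone. The Z geometry is the thermodynamic outcome under these reversible conditions, because the E isomer would force the 4-methoxyphenyl ring against the C4 aryl ring whereas the Z isomer places it next to the small O1.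

Step 6
Reactants: 11 (5Z)-3-(3,5-dibromo-4-methoxybenzoyl)-4-(3,5-dibromo-4-methoxyphenyl)-5-[(4-methoxyphenyl)methylidene]furan-2(5H)-one
Product: 12 cadiolide A, (5Z)-3-(3,5-dibromo-4-hydroxybenzoyl)-4-(3,5-dibromo-4-hydroxyphenyl)-5-[(4-hydroxyphenyl)methylidene]furan-2(5H)-one
Conditions: BBr3 (10 equiv), CH2Cl2, −78 °C → rt, dark; then H2O
Reagents that add atoms: none
Why: Lewis-acid ether cleavage: BBr3 coordinates each methoxy oxygen and bromide removes the methyl group by SN2, the aryloxyboron species being hydrolysed on work-up; lactone, diaryl ketone and aryl C–Br bonds should not react with BBr3 at or below room temperature, and the Z alkene, being the thermodynamic isomer, is not endangered by the HBr formed.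

## Compound list

1 | 3,5-dibromo-4-methoxybenzaldehyde | COc1c(Br)cc(C=O)cc1Br | starting material
2 | 1,3-dibromo-5-ethynyl-2-methoxybenzene | COc1c(Br)cc(C#C)cc1Br | intermediate
3 | rac-1,3-bis(3,5-dibromo-4-methoxyphenyl)prop-2-yn-1-ol | COc1c(Br)cc(cc1Br)C(O)C#Cc1cc(Br)c(OC)c(Br)c1 | intermediate
4 | 1,3-bis(3,5-dibromo-4-methoxyphenyl)prop-2-yn-1-one | COc1c(Br)cc(cc1Br)C(=O)C#Cc1cc(Br)c(OC)c(Br)c1 | intermediate
5 | 5-ethoxy-4-methyl-1,3-oxazole | CCOc1c(C)nco1 | starting material
6 | [6-(3,5-dibromo-4-methoxyphenyl)-4-ethoxy-3-methyl-7-oxa-2-azabicyclo[2.2.1]hepta-2,5-dien-5-yl](3,5-dibromo-4-methoxyphenyl)methanone (racemic) | CCOC12OC(N=C1C)C(c1cc(Br)c(OC)c(Br)c1)=C2C(=O)c1cc(Br)c(OC)c(Br)c1 | intermediate (not isolated)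
7 | [4-(3,5-dibromo-4-methoxyphenyl)-2-ethoxyfuran-3-yl](3,5-dibromo-4-methoxyphenyl)methanone | CCOc1occ(-c2cc(Br)c(OC)c(Br)c2)c1C(=O)c1cc(Br)c(OC)c(Br)c1 | intermediate (not isolated)
8 | 3-(3,5-dibromo-4-methoxybenzoyl)-4-(3,5-dibromo-4-methoxyphenyl)furan-2(5H)-one | O=C1OCC(c2cc(Br)c(OC)c(Br)c2)=C1C(=O)c1cc(Br)c(OC)c(Br)c1 | intermediate
9 | 4-methoxybenzaldehyde | COc1ccc(C=O)cc1 | starting material
10 | 3-(3,5-dibromo-4-methoxybenzoyl)-4-(3,5-dibromo-4-methoxyphenyl)-5-[hydroxy(4-methoxyphenyl)methyl]furan-2(5H)-one (racemic mixture of diastereomers) | O=C1OC(C(O)c2ccc(OC)cc2)C(c2cc(Br)c(OC)c(Br)c2)=C1C(=O)c1cc(Br)c(OC)c(Br)c1 | intermediate (not isolated)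
11 | (5Z)-3-(3,5-dibromo-4-methoxybenzoyl)-4-(3,5-dibromo-4-methoxyphenyl)-5-[(4-methoxyphenyl)methylidene]furan-2(5H)-one | O=C1O/C(=C\c2ccc(OC)cc2)C(c2cc(Br)c(OC)c(Br)c2)=C1C(=O)c1cc(Br)c(OC)c(Br)c1 | intermediate
12 | cadiolide A, (5Z)-3-(3,5-dibromo-4-hydroxybenzoyl)-4-(3,5-dibromo-4-hydroxyphenyl)-5-[(4-hydroxyphenyl)methylidene]furan-2(5H)-one | O=C1O/C(=C\c2ccc(O)cc2)C(c2cc(Br)c(O)c(Br)c2)=C1C(=O)c1cc(Br)c(O)c(Br)c1 | target

## Step count, longest linear sequence and least certain steps

Total step count: 6. Longest linear sequence: 6 steps (1 → 2 → 3 → 4 → 8 → 11 → 12); aldehyde 1 enters twice, and 5 and 9 are commercial.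

**Step 4 (key step).**
- What may go wrong: the fully substituted diaryl ynone may be too sluggish a dienophile, so that thermal decomposition or oligomerisation of the oxazole outruns the cycloaddition. Regiochemical leakage (bonding of the ethoxy-bearing carbon to the aryl-bearing alkyne carbon) or incomplete hydrolysis of the push–pull ethoxyfuran would also cost material.
- Fallback (sets out from 2, returns to the route at 8), the textbook Knoevenagel lactone construction:
  - Markovnikov hydration of 2 (cat. HgSO4/H2SO4 or a gold(I) catalyst, aq MeOH) gives the methyl ketone 1-(3,5-dibromo-4-methoxyphenyl)ethan-1-one F1.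
  - One portion of F1 is α-brominated (CuBr2, EtOAc, reflux) to 2-bromo-1-(3,5-dibromo-4-methoxyphenyl)ethan-1-one F2. The bromide is exchanged for hydroxyl (HCO2Na, aq EtOH, reflux) to give 1-(3,5-dibromo-4-methoxyphenyl)-2-hydroxyethan-1-one F3.
  - A second portion of F1 is C-acylated (NaH, diethyl carbonate, THF, reflux) to ethyl 3-(3,5-dibromo-4-methoxyphenyl)-3-oxopropanoate F4.
  - Heating F3 with F4 in toluene with removal of ethanol (ester exchange through the acylketene) gives the phenacyl keto ester A1 of Alternative 1. Et3N in the same flask closes 8 by intramolecular Knoevenagel condensation.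

**Step 5.**
- What may go wrong: conjugate addition of piperidine or methanol to the doubly activated C4 position, methanolysis of the lactone, retro-aldol reversal with incomplete dehydration, or incomplete equilibration to the Z isomer.
- Fallback (sets out from 8, returns at 11), which replaces the reversible amine-mediated condensation by an irreversible Lewis-acid aldol addition of a preformed nucleophile followed by a separate elimination:
  - 8 is converted with TBSOTf and i-Pr2NEt in CH2Cl2 into the 2-silyloxyfuran [2-(tert-butyldimethylsilyloxy)-4-(3,5-dibromo-4-methoxyphenyl)furan-3-yl](3,5-dibromo-4-methoxyphenyl)methanone F5.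
  - In the same flask F5 undergoes a TBSOTf-promoted vinylogous Mukaiyama aldol addition to 9. This gives the silyl ether 5-[(tert-butyldimethylsilyloxy)(4-methoxyphenyl)methyl]-3-(3,5-dibromo-4-methoxybenzoyl)-4-(3,5-dibromo-4-methoxyphenyl)furan-2(5H)-one F6.
  - DBU then expels the silanolate by E1cB elimination and gives 11.

**Step 6.**
- What may go wrong: incomplete cleavage of the two hindered, electron-poor 2,6-dibromoanisole ethers, leading to mixtures of partly methylated phenols. Addition of HBr to the exocyclic alkene or light-induced Z/E scrambling during the long exposure needed for complete demethylation are further risks.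
- Fallback (sets out from 8, returns at 12), which moves the deprotection in front of the sensitive dienyl lactone and ends with a protecting-group-free condensation:
  - 8 is demethylated with BBr3 in CH2Cl2 to the bisphenol 3-(3,5-dibromo-4-hydroxybenzoyl)-4-(3,5-dibromo-4-hydroxyphenyl)furan-2(5H)-one F7.
  - F7 is condensed with commercial 4-hydroxybenzaldehyde (piperidinium acetate, EtOH, 60 °C) directly to 12.

**Step 2.**
- What may go wrong: incomplete metalation of the alkyne, so that residual EtMgBr adds to aldehyde 1, or slow halogen–magnesium exchange that scrambles the aryl bromides.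
- Fallback (sets out from 1, returns at 4, bypassing 3), which replaces carbonyl addition plus oxidation by a direct acylation of the alkyne:
  - Pinnick oxidation of 1 (NaClO2, NaH2PO4, 2-methyl-2-butene, aq t-BuOH) gives 3,5-dibromo-4-methoxybenzoic acid F8.
  - SOCl2 (cat. DMF) converts F8 into 3,5-dibromo-4-methoxybenzoyl chloride F9.
  - Copper-catalysed, palladium-free coupling of F9 with alkyne 2 (CuI cat., Et3N, THF, rt) gives ynone 4.

## Further compounds

F1 | step 4 | 1-(3,5-dibromo-4-methoxyphenyl)ethan-1-one | COc1c(Br)cc(cc1Br)C(C)=O
F2 | step 4 | 2-bromo-1-(3,5-dibromo-4-methoxyphenyl)ethan-1-one | COc1c(Br)cc(cc1Br)C(=O)CBr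
F3 | step 4 | 1-(3,5-dibromo-4-methoxyphenyl)-2-hydroxyethan-1-one | COc1c(Br)cc(cc1Br)C(=O)CO
F4 | step 4 | ethyl 3-(3,5-dibromo-4-methoxyphenyl)-3-oxopropanoate | CCOC(=O)CC(=O)c1cc(Br)c(OC)c(Br)c1
F5 | step 5 | [2-(tert-butyldimethylsilyloxy)-4-(3,5-dibromo-4-methoxyphenyl)furan-3-yl](3,5-dibromo-4-methoxyphenyl)methanone | CC(C)(C)[Si](C)(C)Oc1occ(-c2cc(Br)c(OC)c(Br)c2)c1C(=O)c1cc(Br)c(OC)c(Br)c1
F6 | step 5 | 5-[(tert-butyldimethylsilyloxy)(4-methoxyphenyl)methyl]-3-(3,5-dibromo-4-methoxybenzoyl)-4-(3,5-dibromo-4-methoxyphenyl)furan-2(5H)-one (racemic mixture of diastereomers) | O=C1OC(C(O[Si](C)(C)C(C)(C)C)c2ccc(OC)cc2)C(c2cc(Br)c(OC)c(Br)c2)=C1C(=O)c1cc(Br)c(OC)c(Br)c1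
F7 | step 6 | 3-(3,5-dibromo-4-hydroxybenzoyl)-4-(3,5-dibromo-4-hydroxyphenyl)furan-2(5H)-one | O=C1OCC(c2cc(Br)c(O)c(Br)c2)=C1C(=O)c1cc(Br)c(O)c(Br)c1
F8 | step 2 | 3,5-dibromo-4-methoxybenzoic acid | COc1c(Br)cc(cc1Br)C(O)=O
F9 | step 2 | 3,5-dibromo-4-methoxybenzoyl chloride | COc1c(Br)cc(cc1Br)C(Cl)=O
A1 | alternative 1 | 2-(3,5-dibromo-4-methoxyphenyl)-2-oxoethyl 3-(3,5-dibromo-4-methoxyphenyl)-3-oxopropanoate | COc1c(Br)cc(cc1Br)C(=O)COC(=O)CC(=O)c1cc(Br)c(OC)c(Br)c1
A2 | alternative 2 | tert-butyl 2-(3,5-dibromo-4-methoxybenzoyl)-3-(3,5-dibromo-4-methoxyphenyl)-3-oxopropanoate | CC(C)(C)OC(=O)C(C(=O)c1cc(Br)c(OC)c(Br)c1)C(=O)c1cc(Br)c(OC)c(Br)c1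
A3 | alternative 2 | tert-butyl (2Z)-2-(3,5-dibromo-4-methoxybenzoyl)-3-(3,5-dibromo-4-methoxyphenyl)-3-(trifluoromethylsulfonyloxy)prop-2-enoate | CC(C)(C)OC(=O)/C(C(=O)c1cc(Br)c(OC)c(Br)c1)=C(\OS(=O)(=O)C(F)(F)F)c1cc(Br)c(OC)c(Br)c1
A4 | alternative 2 | (2Z)-2-(3,5-dibromo-4-methoxybenzoyl)-3-(3,5-dibromo-4-methoxyphenyl)-5-(4-methoxyphenyl)pent-2-en-4-ynoic acid | OC(=O)/C(C(=O)c1cc(Br)c(OC)c(Br)c1)=C(\C#Cc1ccc(OC)cc1)c1cc(Br)c(OC)c(Br)c1
A5 | alternative 2 | 3-(3,5-dibromo-4-methoxybenzoyl)-4-(3,5-dibromo-4-methoxyphenyl)-6-(4-methoxyphenyl)-2H-pyran-2-one | O=C1OC(c2ccc(OC)cc2)=CC(c2cc(Br)c(OC)c(Br)c2)=C1C(=O)c1cc(Br)c(OC)c(Br)c1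
A6 | alternative 3 | 3-(3,5-dibromo-4-methoxybenzoyl)-4-hydroxyfuran-2(5H)-one | COc1c(Br)cc(cc1Br)C(=O)C1=C(O)COC1=O
A7 | alternative 3 | 4-(3,5-dibromo-4-methoxybenzoyl)-5-oxo-2,5-dihydrofuran-3-yl trifluoromethanesulfonate | COc1c(Br)cc(cc1Br)C(=O)C1=C(OS(=O)(=O)C(F)(F)F)COC1=O
A8 | alternative 3 | (3,5-dibromo-4-methoxyphenyl)boronic acid | COc1c(Br)cc(cc1Br)B(O)O
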